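In days, Tuesday's feed of 1.0 h lasts 0.0417 d and Friday's feed of 0.20 h lasts 0.00833 d, while the asked reading comes at 6.0 d.

| setting | spring | autumn | winter | Friday's | Monday's | Sunday's | Thursday's | Tuesday's |
|---|---|---|---|---|---|---|---|---|
| starting complex | 0.28 M | 0.44 M | 0.20 M | 0.20 M | 0.20 M | 0.20 M | 0.20 M | 0.20 M |
| incoming ligand | 0.24 M (fed, over 0.20 h) | 0.24 M (fed, over 0.20 h) | 0.12 M (fed, over 0.20 h) | 0.240 M (fed, over 0.20 h) | 0.240 M (fed, over 0.30 h) | 0.240 M (fed, over 0.40 h) | 0.240 M (fed, over 0.60 h) | 0.240 M (fed, over 1.0 h) |
| remark | run made earlier | run made earlier | run made earlier |  |  |  |  |  |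
| time |  |  |  | 6.0 d | 6.0 d | 6.0 d | 6.0 d | 6.0 d |

| run | time / d | complex with one exchanged / % | starting complex / % |
|---|---|---|---|
| spring | 0.500 | 19.3 | 49.8 |
| spring | 1.04 | 24.1 | 47.1 |
| spring | 2.50 | 30.0 | 42.1 |
| spring | 6.00 | 29.7 | 43.1 |
| autumn | 0.500 | 19.0 | 64.0 |
| autumn | 1.04 | 22.9 | 62.7 |
| autumn | 2.50 | 25.9 | 58.1 |
| autumn | 6.00 | 25.9 | 59.8 |
| winter | 0.500 | 18.1 | 64.2 |
| winter | 1.04 | 19.3 | 61.7 |
| winter | 2.50 | 23.9 | 58.8 |
| winter | 6.00 | 28.1 | 57.1 |

(scatter of a reading: 1 percentage point)

- the numbers in the tables scatter by 1 percentage point (one standard deviation)
- "hardly changes" means that all values lie within two and a half points (for a concentration: within two and a half percent of the largest)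

1. amount of complex with one exchanged at the end, in percent of the starting complex charged for Friday's, Monday's, Sunday's, Thursday's, Tuesday's, in this order
2. how that number moves from the first to the last of them (rises all the way / hardly changes / falls, then rises / falls all the way / rises, then falls)

A steady feed delivers its average portion of incoming ligand at half the dosing time. Winter's first reading comes much later than the end of Tuesday's feed, so each flask is treated here as one shot given at the midpoint of its feed. The two ends of the series then differ by a shift of the clock of 0.0167 d, the feed lag, which is half the difference of the dosing times. A curve read at a late time moves by the lag times its slope there, and the flasks between the ends lie on a straight line in dosing time.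

The slope comes from the readings. Winter's complex with one exchanged climbs 4.2 percentage points in 3.50 d over the last interval, more than in spring or autumn. With the lag, that gives a shift of 0.02 points between the ends. The level is borrowed: spring has the most ligand per complex among the earlier runs, at 0.857 against 1.20 here, and it ends at 29.7%. So the committed row is flat near that reading.

The weak link is the slope, taken from a flask with a different charge. Spring's climb between its first two readings, 4.8 points in 0.540 d, is a far harder test, and it gives 0.15 points, to be set beside a scatter of 1 point.

The forecast gave 29.5% to 29.7%, hardly changes, on the ground that “Feed time (at most 1 h) only alters the early distribution, which is erased by 6 d.”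

The simulation gives 29.7% for Friday's and 29.7% for Tuesday's, hardly changes, and feeding bit by bit rather than at once barely touches Tuesday's value.

    starting complex + incoming ligand ⇌ leaving ligand + complex with one exchanged (K = 44.0, k = 0.790 /M/h)
    complex with one exchanged + incoming ligand ⇌ leaving ligand + complex with two exchanged (K = 11.0, k = 2.20 /M/h)
    complex with one exchanged + incoming ligand → over-reaction product (k = 0.770 /M/h)

Complex with one exchanged stood at 1.79% in Friday's flask at the end of its feed, at 0.00833 d, and at 7.26% in Tuesday's flask at the end of its feed, at 0.0417 d; by 6.0 d the two stood at 29.7% and 29.7%, with incoming ligand, the limiting reagent, down to 1.6% of its charge in Friday's. Friday's complex with two exchanged falls from 16.7% at 3.00 d to 9.33% at 6.00 d and on to 0.347% at 60.0 d, so the lag of 0.0167 d times the mean slope of the first interval gives only a rough 0.041 points, the curve flattening by 6.0 d; at that time Tuesday's stands at 9.36% and Friday's at 9.33%, 0.030 points apart.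

The earlier runs and the new flask are simulated on assumed constants, and the scatter is random.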